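## Retrosynthetic overview

1. The target comes from its 20,21-acetonide/23-O-TBS derivative. The only ring (28-membered) is closed last, at C17–C18, by intramolecular B-alkyl Suzuki–Miyaura coupling of the 9-BBN adduct of a C18=C19 vinyl group onto a C17 bromodiene.
2. The bromodiene comes from a C15 alkenyl boronate and (E)-2-bromo-1-iodo-3-methoxypropene by iodide-selective Suzuki coupling, which fixes the 16Z geometry.
3. Key step: the C12–C13 bond and the C13 stereocentre are made together by nickel-catalysed enantioconvergent radical coupling of the C12 alkylzinc (carrying the whole ester–amide chain) with a racemic γ-chloro-alkenylboronate.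
4. The ester comes from (2S,4S)-12-bromo-2,4-dimethyldodecanoic acid (two zirconium-catalysed carboaluminations of 10-bromodecene) and a hydroxy amide.
5. The hydroxy amide comes from (S)-2-hydroxypentanoic acid and a C18–C24 amine: C23 from (S)-4-chloro-3-hydroxybutanenitrile, C20/C21 by Brown anti-diol allylboration.

## Assumptions and notation

- Assumption (numbering): chain atoms are C1 (lactone carbonyl) to C24 (CH2N); the 2-hydroxypentanoyl unit is C1′–C5′. The target SMILES reads as 2S,4S,13R,14E,16Z,20R,21S,23S,2′S.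
- Assumption (ligand sense): (S,S)-BnCH2-Pybox is taken to give 13R by analogy with the parent allylic chloride couplings; if a model coupling shows the opposite sense, the (R,R)-ligand is used.
- TBS = tert-butyl(dimethyl)silyl; Bpin = 4,4,5,5-tetramethyl-1,3,2-dioxaborolan-2-yl; Ipc = isopinocampheyl from (−)-α-pinene; (NMI)2ZrCl2 = bis(1-neomenthylindenyl)zirconium dichloride; MAO = methylaluminoxane, (MeAlO)n.

## Route

Step 1
Reactants: 1 5-bromopent-1-ene; 2 1,5-dibromopentane
Product: 4 10-bromodec-1-ene, via pent-4-enylmagnesium bromide 3 (not isolated)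
Conditions: 1, Mg, THF, 40 °C; then 2 (3 equiv), Li2CuCl4 (3 mol%), THF, −10 °C → rt
Reagents that add atoms: none
Why: Kochi-type copper-catalysed Grignard–alkyl bromide coupling; excess dibromide suppresses double coupling and the pent-4-enyl Grignard cannot ring-close.

Step 2
Reactants: 4 10-bromodec-1-ene; 5 bromoethene
Product: 7 (4S)-12-bromo-4-methyldodec-1-ene, via alkylalane 6 (not isolated)
Conditions: Me3Al (2 equiv), (+)-(NMI)2ZrCl2 (4 mol%), MAO (1 equiv), CH2Cl2, 0 °C → rt; evaporate; Zn(OTf)2 (1 equiv), DMF, 70 °C; then 5 (4 equiv), Pd(DPEphos)Cl2 (3 mol%), i-Bu2AlH (6 mol%), DMF, rt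
Reagents that add atoms: trimethylaluminium, C[Al](C)C
Why: Negishi's zirconium-catalysed asymmetric carboalumination (ZACA) adds Me–Al across the terminal alkene with face selection by the chiral zirconocene and sets C4 as S (about 75–90% ee); the alane is passed to zinc and vinylated by palladium-catalysed Negishi coupling in the same pot, and the primary C–Br bond is inert.

Step 3
Reactants: 7 (4S)-12-bromo-4-methyldodec-1-ene
Product: 9 (2S,4S)-12-bromo-2,4-dimethyldodecan-1-ol, via alkylalane 8 (not isolated)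
Conditions: Me3Al (2 equiv), (+)-(NMI)2ZrCl2 (4 mol%), MAO (1 equiv), CH2Cl2, 0 °C → rt; then O2, 0 °C; aq. NaOH; chromatography (anti isomer removed)
Reagents that add atoms: trimethylaluminium, C[Al](C)C; dioxygen, O=O
Why: A second ZACA with the same catalyst antipode sets C2 syn to C4 and O2 oxidises the C–Al bond with retention; once the anti diastereomer is removed, the syn (2S,4S) alcohol is ≥95% ee by statistical amplification.

Step 4
Reactants: 9 (2S,4S)-12-bromo-2,4-dimethyldodecan-1-ol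
Product: 10 (2S,4S)-12-bromo-2,4-dimethyldodecanoic acid
Conditions: TEMPO (7 mol%), NaOCl (2 mol%), NaClO2 (2 equiv), MeCN/phosphate buffer pH 6.7, 35 °C
Reagents that add atoms: sodium chlorite, [Na+].[O-]Cl=O
Why: Zhao's TEMPO/hypochlorite-catalysed, chlorite-driven oxidation takes the primary alcohol to the acid under near-neutral conditions that do not epimerise C2 or touch the bromide.

Step 5
Reactants: 11 (3S)-4-chloro-3-hydroxybutanenitrile
Product: 12 (3S)-4-azido-3-hydroxybutanenitrile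
Conditions: NaN3 (1.5 equiv), DMF, 75 °C
Reagents that add atoms: sodium azide, [Na+].[N-]=[N+]=[N-]
Why: SN2 displacement of the primary chloride (directly or through the epoxide) leaves the C–O stereocentre (future C23) untouched.

Step 6
Reactants: 12 (3S)-4-azido-3-hydroxybutanenitrile
Product: 13 (3S)-4-azido-3-(TBS-oxy)butanenitrile
Conditions: TBSCl, imidazole, DMF, rt
Reagents that add atoms: tert-butyl(chloro)dimethylsilane, CC(C)(C)[Si](C)(C)Cl
Why: Standard imidazole-promoted silylation of the secondary alcohol.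

Step 7
Reactants: 13 (3S)-4-azido-3-(TBS-oxy)butanenitrile
Product: 14 (3S)-4-azido-3-(TBS-oxy)butanal
Conditions: i-Bu2AlH (1.1 equiv), CH2Cl2, −78 °C; then aq. KNaC4H4O6, rt
Reagents that add atoms: water, O
Why: Partial reduction of the nitrile by i-Bu2AlH stops at the aluminium aldimine, which is hydrolysed on work-up; at −78 °C the azide and silyl ether are not attacked.

Step 8
Reactants: 15 3-bromoprop-1-yne
Product: 17 4,4,5,5-tetramethyl-2-(propa-1,2-dien-1-yl)-1,3,2-dioxaborolane, via allenylmagnesium bromide 16 (not isolated)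
Conditions: Mg, HgCl2 (1 mol%), Et2O, 0 °C; then i-PrOBpin, −78 °C → rt
Reagents that add atoms: 2-isopropoxy-4,4,5,5-tetramethyl-1,3,2-dioxaborolane, CC(C)OB1OC(C)(C)C(C)(C)O1
Why: Propargyl bromide gives the allenyl Grignard reagent, which is borylated by the alkoxyboronate to the allenyl boronate (Grignard borylation).

Step 9
Reactants: 14 (3S)-4-azido-3-(TBS-oxy)butanal; 17 4,4,5,5-tetramethyl-2-(propa-1,2-dien-1-yl)-1,3,2-dioxaborolane
Product: 20 (3R,4S,6S)-7-azido-6-(TBS-oxy)hept-1-ene-3,4-diol, via allylborane 18 (not isolated), via borinate 19 (not isolated)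
Conditions: 17, (+)-Ipc2BH [from (−)-α-pinene], THF, −25 → 0 °C; 14, −78 °C, 4 h; then 3 M NaOH, 30% H2O2, 0 °C → rt
Reagents that add atoms: hydrogen peroxide, OO
Why: Brown's anti-diol allylboration: hydroboration of the allenyl boronate gives the (E)-γ-boryl allylborane, the E geometry gives the anti relationship through a chair Zimmerman–Traxler transition state, the Ipc groups select the aldehyde face (C21 = S, C20 = R, overriding the β-silyloxy centre), and both C–B bonds are oxidised with retention.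

Step 10
Reactants: 20 (3R,4S,6S)-7-azido-6-(TBS-oxy)hept-1-ene-3,4-diol
Product: 21 (4S,5R)-4-[(2S)-3-azido-2-(TBS-oxy)propyl]-5-ethenyl-2,2-dimethyl-1,3-dioxolane
Conditions: 2,2-dimethoxypropane, pyridinium p-toluenesulfonate (5 mol%), CH2Cl2, rt
Reagents that add atoms: 2,2-dimethoxypropane, COC(C)(C)OC
Why: Acid-catalysed transacetalisation protects the erythro 1,2-diol as the cis-dioxolane without loss of the secondary TBS ether.

Step 11
Reactants: 21 (4S,5R)-4-[(2S)-3-azido-2-(TBS-oxy)propyl]-5-ethenyl-2,2-dimethyl-1,3-dioxolane; 22 (2S)-2-hydroxypentanoic acid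
Product: 24 (2S)-N-{(2S)-2-(TBS-oxy)-3-[(4S,5R)-5-ethenyl-2,2-dimethyl-1,3-dioxolan-4-yl]propyl}-2-hydroxypentanamide, via amine 23 (not isolated)
Conditions: PMe3, THF/H2O, rt; concentrate; 22, EDC·HCl, HOBt, i-Pr2NEt, CH2Cl2, 0 °C → rt
Reagents that add atoms: none
Why: Staudinger reduction frees the primary amine, which is acylated chemoselectively over the hydroxyl groups in a carbodiimide/HOBt coupling; the α-hydroxy acid does not racemise.

Step 12
Reactants: 10 (2S,4S)-12-bromo-2,4-dimethyldodecanoic acid; 24 (2S)-N-{(2S)-2-(TBS-oxy)-3-[(4S,5R)-5-ethenyl-2,2-dimethyl-1,3-dioxolan-4-yl]propyl}-2-hydroxypentanamide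
Product: 26 (2S)-1-({(2S)-2-(TBS-oxy)-3-[(4S,5R)-5-ethenyl-2,2-dimethyl-1,3-dioxolan-4-yl]propyl}amino)-1-oxopentan-2-yl (2S,4S)-12-bromo-2,4-dimethyldodecanoate, via mixed anhydride 25 (not isolated)
Conditions: 10, 2,4,6-trichlorobenzoyl chloride, Et3N, THF, rt; then 24, DMAP, toluene, rt
Reagents that add atoms: none
Why: Yamaguchi esterification: DMAP transfers the α-branched acyl group from the mixed anhydride to the only free (secondary) hydroxyl, with no epimerisation at C2 or C2′.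

Step 13
Reactants: 27 3-chlorobut-1-yne (racemic)
Product: 28 (E)-2-(3-chlorobut-1-en-1-yl)-4,4,5,5-tetramethyl-1,3,2-dioxaborolane (racemic)
Conditions: pinacolborane (1.1 equiv), Cp2Zr(H)Cl (5 mol%), Et3N (5 mol%), neat, 50 °C
Reagents that add atoms: pinacolborane, B1OC(C)(C)C(C)(C)O1
Why: Zirconium-catalysed syn hydroboration of the terminal alkyne gives the E-alkenyl boronate and leaves the propargylic C–Cl bond intact.

Step 14 (key step)
Reactants: 26 (2S)-1-({(2S)-2-(TBS-oxy)-3-[(4S,5R)-5-ethenyl-2,2-dimethyl-1,3-dioxolan-4-yl]propyl}amino)-1-oxopentan-2-yl (2S,4S)-12-bromo-2,4-dimethyldodecanoate; 28 (E)-2-(3-chlorobut-1-en-1-yl)-4,4,5,5-tetramethyl-1,3,2-dioxaborolane (racemic)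
Product: 30 (2S)-1-({(2S)-2-(TBS-oxy)-3-[(4S,5R)-5-ethenyl-2,2-dimethyl-1,3-dioxolan-4-yl]propyl}amino)-1-oxopentan-2-yl (2S,4S,13R,14E)-2,4,13-trimethyl-15-(Bpin)pentadec-14-enoate, via alkylzinc bromide 29 (not isolated)
Conditions: Zn dust (2 equiv, activated with I2 5 mol%), DMA, 60 °C; then NiCl2·glyme (10 mol%), (S,S)-BnCH2-Pybox (13 mol%), NaCl (4 equiv), 28 (2 equiv), DMA/DMF 1:1, −10 °C, 24 h
Reagents that add atoms: none
Why: Proposed new method: the alkylnickel formed by transmetalation from 29 abstracts chlorine from either enantiomer of 28 to give one planar 1-boryl-3-methylallyl radical, which is captured by the chiral Pybox–nickel centre, and reductive elimination from trivalent nickel forms C12–C13 at the methyl-bearing terminus (remote from the π-acceptor boryl group, so the product stays a conjugated E-alkenyl boronate) and sets 13R by catalyst control; the closest known reaction type is the nickel/Pybox stereoconvergent Negishi coupling of racemic secondary allylic chlorides with alkylzinc halides (regiocontrol by a conjugating ester or a bulky group), and Bpin tolerance is known from nickel-catalysed alkylzinc couplings of α-haloboronates; ester, secondary amide, silyl ether, acetonide and the terminal alkene are compatible with alkylzinc halides at −10 °C.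

Step 15
Reactants: 31 3-methoxyprop-1-yne
Product: 32 (1E)-2-bromo-1-iodo-3-methoxyprop-1-ene
Conditions: IBr (1.05 equiv), CH2Cl2, −78 → 0 °C, dark
Reagents that add atoms: iodine monobromide, IBr
Why: Electrophilic anti iodobromination through an iodonium ion places iodine on the terminal carbon and bromine on the internal carbon, trans to each other, so iodine is cis to CH2OMe.

Step 16
Reactants: 30 (2S)-1-({(2S)-2-(TBS-oxy)-3-[(4S,5R)-5-ethenyl-2,2-dimethyl-1,3-dioxolan-4-yl]propyl}amino)-1-oxopentan-2-yl (2S,4S,13R,14E)-2,4,13-trimethyl-15-(Bpin)pentadec-14-enoate; 32 (1E)-2-bromo-1-iodo-3-methoxyprop-1-ene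
Product: 33 (2S)-1-({(2S)-2-(TBS-oxy)-3-[(4S,5R)-5-ethenyl-2,2-dimethyl-1,3-dioxolan-4-yl]propyl}amino)-1-oxopentan-2-yl (2S,4S,13R,14E,16E)-17-bromo-18-methoxy-2,4,13-trimethyloctadeca-14,16-dienoate
Conditions: 32 (1.5 equiv), Pd(PPh3)4 (5 mol%), aq. K3PO4 (3 equiv), THF, 40 °C
Reagents that add atoms: none
Why: Suzuki–Miyaura coupling with retention at both alkenes; zerovalent palladium inserts into the terminal C–I bond far faster than into the hindered internal C–Br bond, so C15 ends up cis to CH2OMe and the bromide is kept for the ring closure.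

Step 17
Reactants: 33 (2S)-1-({(2S)-2-(TBS-oxy)-3-[(4S,5R)-5-ethenyl-2,2-dimethyl-1,3-dioxolan-4-yl]propyl}amino)-1-oxopentan-2-yl (2S,4S,13R,14E,16E)-17-bromo-18-methoxy-2,4,13-trimethyloctadeca-14,16-dienoate
Product: 35 20,21-O-isopropylidene-23-O-TBS derivative of the target macrocycle, via alkylborane 34 (not isolated)
Conditions: 9-BBN dimer (1.5 equiv B–H), THF, 0 °C → rt; then slow addition to Pd(dppf)Cl2 (20 mol%), AsPh3 (40 mol%), Cs2CO3 (3 equiv), DMF/THF/H2O, 50 °C, final 1 mM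
Reagents that add atoms: none
Why: 9-BBN hydroborates only the monosubstituted alkene (anti-Markovnikov, boron at C18), and intramolecular B-alkyl Suzuki–Miyaura coupling onto the C17 bromide under high dilution closes the 28-membered ring with retention, giving the 16Z diene.

Step 18
Reactants: 35 20,21-O-isopropylidene-23-O-TBS derivative of the target macrocycle
Product: 36 CNP0511044.2 (target)
Conditions: 48% aq. HF, MeCN, 0 °C → rt
Reagents that add atoms: none
Why: Aqueous HF cleaves the TBS ether and hydrolyses the acetonide in one global acidic deprotection, mild enough for the lactone, the amide and the allylic methyl ether of the diene.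

## Compound list

1 | 5-bromopent-1-ene | C=CCCCBr | starting material
2 | 1,5-dibromopentane | BrCCCCCBr | starting material
3 | pent-4-en-1-ylmagnesium bromide | C=CCCC[Mg]Br | intermediate
4 | 10-bromodec-1-ene | C=CCCCCCCCCBr | intermediate
5 | bromoethene | C=CBr | starting material
6 | [(2S)-10-bromo-2-methyldecyl]dimethylaluminium | C[Al](C)C[C@@H](C)CCCCCCCCBr | intermediate
7 | (4S)-12-bromo-4-methyldodec-1-ene | C=CC[C@@H](C)CCCCCCCCBr | intermediate
8 | [(2S,4S)-12-bromo-2,4-dimethyldodecyl]dimethylaluminium | C[Al](C)C[C@@H](C)C[C@@H](C)CCCCCCCCBr | intermediate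
9 | (2S,4S)-12-bromo-2,4-dimethyldodecan-1-ol | OC[C@@H](C)C[C@@H](C)CCCCCCCCBr | intermediate
10 | (2S,4S)-12-bromo-2,4-dimethyldodecanoic acid | OC(=O)[C@@H](C)C[C@@H](C)CCCCCCCCBr | intermediate
11 | (3S)-4-chloro-3-hydroxybutanenitrile | N#CC[C@H](O)CCl | starting material
12 | (3S)-4-azido-3-hydroxybutanenitrile | N#CC[C@H](O)CN=[N+]=[N-] | intermediate
13 | (3S)-4-azido-3-(TBS-oxy)butanenitrile | N#CC[C@H](O[Si](C)(C)C(C)(C)C)CN=[N+]=[N-] | intermediate
14 | (3S)-4-azido-3-(TBS-oxy)butanal | O=CC[C@H](O[Si](C)(C)C(C)(C)C)CN=[N+]=[N-] | intermediate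
15 | 3-bromoprop-1-yne | C#CCBr | starting material
16 | propa-1,2-dien-1-ylmagnesium bromide | C=C=C[Mg]Br | intermediate
17 | 4,4,5,5-tetramethyl-2-(propa-1,2-dien-1-yl)-1,3,2-dioxaborolane | C=C=CB1OC(C)(C)C(C)(C)O1 | intermediate
18 | [(2E)-3-(Bpin)prop-2-en-1-yl]bis(isopinocampheyl)borane, both Ipc from (−)-α-pinene | CC1(C)OB(/C=C/CB([C@H]2C[C@H]3C[C@@H]([C@@H]2C)C3(C)C)[C@H]2C[C@H]3C[C@@H]([C@@H]2C)C3(C)C)OC1(C)C | intermediate
19 | (3R,4S,6S)-7-azido-6-(TBS-oxy)-3-(Bpin)hept-1-en-4-yl bis(isopinocampheyl)borinate | C=C[C@@H](B1OC(C)(C)C(C)(C)O1)[C@@H](OB([C@H]2C[C@H]3C[C@@H]([C@@H]2C)C3(C)C)[C@H]2C[C@H]3C[C@@H]([C@@H]2C)C3(C)C)C[C@H](O[Si](C)(C)C(C)(C)C)CN=[N+]=[N-] | intermediate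
20 | (3R,4S,6S)-7-azido-6-(TBS-oxy)hept-1-ene-3,4-diol | C=C[C@@H](O)[C@@H](O)C[C@H](O[Si](C)(C)C(C)(C)C)CN=[N+]=[N-] | intermediate
21 | (4S,5R)-4-[(2S)-3-azido-2-(TBS-oxy)propyl]-5-ethenyl-2,2-dimethyl-1,3-dioxolane | C=C[C@H]1OC(C)(C)O[C@H]1C[C@H](O[Si](C)(C)C(C)(C)C)CN=[N+]=[N-] | intermediate
22 | (2S)-2-hydroxypentanoic acid | CCC[C@H](O)C(=O)O | starting material
23 | (2S)-2-(TBS-oxy)-3-[(4S,5R)-5-ethenyl-2,2-dimethyl-1,3-dioxolan-4-yl]propan-1-amine | C=C[C@H]1OC(C)(C)O[C@H]1C[C@H](O[Si](C)(C)C(C)(C)C)CN | intermediate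
24 | (2S)-N-{(2S)-2-(TBS-oxy)-3-[(4S,5R)-5-ethenyl-2,2-dimethyl-1,3-dioxolan-4-yl]propyl}-2-hydroxypentanamide | CCC[C@H](O)C(=O)NC[C@@H](O[Si](C)(C)C(C)(C)C)C[C@@H]1OC(C)(C)O[C@@H]1C=C | intermediate
25 | (2S,4S)-12-bromo-2,4-dimethyldodecanoic 2,4,6-trichlorobenzoic anhydride | O=C(OC(=O)c1c(Cl)cc(Cl)cc1Cl)[C@@H](C)C[C@@H](C)CCCCCCCCBr | intermediate
26 | (2S)-1-({(2S)-2-(TBS-oxy)-3-[(4S,5R)-5-ethenyl-2,2-dimethyl-1,3-dioxolan-4-yl]propyl}amino)-1-oxopentan-2-yl (2S,4S)-12-bromo-2,4-dimethyldodecanoate | CCC[C@H](OC(=O)[C@@H](C)C[C@@H](C)CCCCCCCCBr)C(=O)NC[C@@H](O[Si](C)(C)C(C)(C)C)C[C@@H]1OC(C)(C)O[C@@H]1C=C | intermediate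
27 | 3-chlorobut-1-yne (racemic) | C#CC(C)Cl | starting material
28 | (E)-2-(3-chlorobut-1-en-1-yl)-4,4,5,5-tetramethyl-1,3,2-dioxaborolane (racemic) | CC(Cl)/C=C/B1OC(C)(C)C(C)(C)O1 | intermediate
29 | alkylzinc bromide of 26 (ZnBr in place of Br at C12) | CCC[C@H](OC(=O)[C@@H](C)C[C@@H](C)CCCCCCCC[Zn]Br)C(=O)NC[C@@H](O[Si](C)(C)C(C)(C)C)C[C@@H]1OC(C)(C)O[C@@H]1C=C | intermediate
30 | (2S)-1-({(2S)-2-(TBS-oxy)-3-[(4S,5R)-5-ethenyl-2,2-dimethyl-1,3-dioxolan-4-yl]propyl}amino)-1-oxopentan-2-yl (2S,4S,13R,14E)-2,4,13-trimethyl-15-(Bpin)pentadec-14-enoate | CCC[C@H](OC(=O)[C@@H](C)C[C@@H](C)CCCCCCCC[C@@H](C)/C=C/B1OC(C)(C)C(C)(C)O1)C(=O)NC[C@@H](O[Si](C)(C)C(C)(C)C)C[C@@H]2OC(C)(C)O[C@@H]2C=C | intermediate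
31 | 3-methoxyprop-1-yne | C#CCOC | starting material
32 | (1E)-2-bromo-1-iodo-3-methoxyprop-1-ene | I/C=C(\COC)Br | intermediate
33 | (2S)-1-({(2S)-2-(TBS-oxy)-3-[(4S,5R)-5-ethenyl-2,2-dimethyl-1,3-dioxolan-4-yl]propyl}amino)-1-oxopentan-2-yl (2S,4S,13R,14E,16E)-17-bromo-18-methoxy-2,4,13-trimethyloctadeca-14,16-dienoate | CCC[C@H](OC(=O)[C@@H](C)C[C@@H](C)CCCCCCCC[C@@H](C)/C=C/C=C(\COC)Br)C(=O)NC[C@@H](O[Si](C)(C)C(C)(C)C)C[C@@H]1OC(C)(C)O[C@@H]1C=C | intermediate
34 | 9-BBN adduct of 33 (9-borabicyclo[3.3.1]nonan-9-yl on C18 in place of the ethenyl CH2 terminus) | CCC[C@H](OC(=O)[C@@H](C)C[C@@H](C)CCCCCCCC[C@@H](C)/C=C/C=C(\COC)Br)C(=O)NC[C@@H](O[Si](C)(C)C(C)(C)C)C[C@@H]1OC(C)(C)O[C@@H]1CCB1C2CCCC1CCC2 | intermediate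
35 | 20,21-O-isopropylidene-23-O-TBS derivative of the target macrocycle (2S,4S,13R,14E,16Z,20R,21S,23S,2′S) | CCC[C@@H]1OC(=O)[C@@H](C)C[C@@H](C)CCCCCCCC[C@@H](C)/C=C/C=C(\COC)CC[C@H]2OC(C)(C)O[C@H]2C[C@H](O[Si](C)(C)C(C)(C)C)CNC1=O | intermediate
36 | CNP0511044.2: (2S,4S,13R,14E,16Z,20R,21S,23S,2′S)-20,21,23-trihydroxy-17-(methoxymethyl)-2,4,13-trimethyl 28-membered macrolactone-lactam (C1 esterified to O2′ of the 2-hydroxypentanoyl unit; N on C24 acylated by C1′) | CCC[C@@H]1OC(=O)[C@@H](C)C[C@@H](C)CCCCCCCC[C@@H](C)/C=C/C=C(\COC)CC[C@@H](O)[C@@H](O)C[C@H](O)CNC1=O | target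

## Step count and risks

Total step count: 18. Longest linear sequence: 11 steps (steps 5, 6, 7, 9, 10, 11, 12, 14, 16, 17, 18).

Steps most likely to fail:

**Step 14 (enantioconvergent nickel coupling on the full-length zinc reagent).** The risks are protonation or slow insertion with the functionalised substrate as the limiting partner, and regio- or enantiocontrol at the boryl-substituted allyl radical. Fallback: take the coupling out of the late stage and run it before fragment union. The fallback sets out from 10. Fischer esterification (MeOH, cat. H2SO4) gives methyl (2S,4S)-12-bromo-2,4-dimethyldodecanoate F1. Zinc insertion gives the simple alkylzinc bromide F2, which is used in excess in the same nickel/Pybox coupling with 28, where ligand and regiochemistry can be tuned on gram scale, to give methyl (2S,4S,13R,14E)-2,4,13-trimethyl-15-(Bpin)pentadec-14-enoate F3. Me3SnOH (1,2-dichloroethane, 80 °C) frees the acid F4, whose Yamaguchi mixed anhydride F5 acylates 24. The route is rejoined at 30.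

**Step 17 (macrocyclising B-alkyl Suzuki coupling).** The risks are oligomerisation, protodeboronation and incomplete chemoselectivity of the hydroboration. Fallback: close the ring at the ester bond instead and form C17–C18 intermolecularly. The fallback sets out from 24 and from 10 (through F1 to F3 as above). F3 is coupled with 32 (Pd(PPh3)4, aq. K3PO4) to give the bromodiene methyl ester F6. 24 is hydroborated with 9-BBN (2.5 equiv; the free hydroxyl is carried as its borinate) to give borane F7, which is cross-coupled with F6 (Pd(dppf)Cl2, AsPh3, Cs2CO3) to give the hydroxy methyl ester F8. Me3SnOH gives the seco acid F9. Yamaguchi macrolactonisation through mixed anhydride F10 (DMAP, toluene, high dilution) returns to 35.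

**Step 2 (one-pot carboalumination–vinylation and its repetition in step 3).** The risks are moderate enantioselectivity per carboalumination and loss of material when the anti isomer is removed. Fallback: set C2 by auxiliary-controlled enolate alkylation instead of a second carboalumination. The fallback sets out from 4. Carboalumination as in step 2 gives alane 6, which is quenched with O2 to give (2S)-10-bromo-2-methyldecan-1-ol F11 (upgraded to ≥98% ee by lipase-catalysed acetylation if needed). Tf2O/2,6-lutidine gives the triflate F12. (4R)-4-Benzyl-3-propanoyl-1,3-oxazolidin-2-one F13 (from propanoyl chloride and the lithiated (R)-4-benzyl-oxazolidinone auxiliary) is converted to its sodium enolate (NaHMDS, −78 °C) and alkylated with F12 at −78 °C, where the primary bromide is inert, to give the imide F14 (C2 set by the auxiliary, dr > 95:5). LiOH/H2O2 cleaves the auxiliary and returns to 10, bypassing 7, 8 and 9.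

## Further compounds

F1 | step 14 | methyl (2S,4S)-12-bromo-2,4-dimethyldodecanoate | COC(=O)[C@@H](C)C[C@@H](C)CCCCCCCCBr
F2 | step 14 | [(9S,11S)-12-methoxy-9,11-dimethyl-12-oxododecyl]zinc bromide | COC(=O)[C@@H](C)C[C@@H](C)CCCCCCCC[Zn]Br
F3 | step 14 | methyl (2S,4S,13R,14E)-2,4,13-trimethyl-15-(Bpin)pentadec-14-enoate | COC(=O)[C@@H](C)C[C@@H](C)CCCCCCCC[C@@H](C)/C=C/B1OC(C)(C)C(C)(C)O1
F4 | step 14 | (2S,4S,13R,14E)-2,4,13-trimethyl-15-(Bpin)pentadec-14-enoic acid | OC(=O)[C@@H](C)C[C@@H](C)CCCCCCCC[C@@H](C)/C=C/B1OC(C)(C)C(C)(C)O1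
F5 | step 14 | mixed anhydride of F4 with 2,4,6-trichlorobenzoic acid | O=C(OC(=O)c1c(Cl)cc(Cl)cc1Cl)[C@@H](C)C[C@@H](C)CCCCCCCC[C@@H](C)/C=C/B1OC(C)(C)C(C)(C)O1
F6 | step 17 | methyl (2S,4S,13R,14E,16E)-17-bromo-18-methoxy-2,4,13-trimethyloctadeca-14,16-dienoate | COC(=O)[C@@H](C)C[C@@H](C)CCCCCCCC[C@@H](C)/C=C/C=C(\COC)Br
F7 | step 17 | bis-9-BBN derivative of 24 (B-alkyl at the former ethenyl terminus, O-borinate at the 2-hydroxyl) | CCC[C@H](OB1C2CCCC1CCC2)C(=O)NC[C@@H](O[Si](C)(C)C(C)(C)C)C[C@@H]1OC(C)(C)O[C@@H]1CCB1C2CCCC1CCC2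
F8 | step 17 | methyl ester of the open-chain hydroxy acid (C1 methyl ester, free 2′-OH, C17–C18 formed, acetonide and TBS in place) | COC(=O)[C@@H](C)C[C@@H](C)CCCCCCCC[C@@H](C)/C=C/C=C(\COC)CC[C@H]1OC(C)(C)O[C@H]1C[C@H](O[Si](C)(C)C(C)(C)C)CNC(=O)[C@@H](O)CCC
F9 | step 17 | open-chain hydroxy acid (seco acid of 35) | OC(=O)[C@@H](C)C[C@@H](C)CCCCCCCC[C@@H](C)/C=C/C=C(\COC)CC[C@H]1OC(C)(C)O[C@H]1C[C@H](O[Si](C)(C)C(C)(C)C)CNC(=O)[C@@H](O)CCC
F10 | step 17 | mixed anhydride of F9 with 2,4,6-trichlorobenzoic acid | O=C(OC(=O)c1c(Cl)cc(Cl)cc1Cl)[C@@H](C)C[C@@H](C)CCCCCCCC[C@@H](C)/C=C/C=C(\COC)CC[C@H]1OC(C)(C)O[C@H]1C[C@H](O[Si](C)(C)C(C)(C)C)CNC(=O)[C@@H](O)CCC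
F11 | step 2 | (2S)-10-bromo-2-methyldecan-1-ol | OC[C@@H](C)CCCCCCCCBr
F12 | step 2 | (2S)-10-bromo-2-methyldecyl trifluoromethanesulfonate | FC(F)(F)S(=O)(=O)OC[C@@H](C)CCCCCCCCBr
F13 | step 2 | (4R)-4-benzyl-3-propanoyl-1,3-oxazolidin-2-one | CCC(=O)N1[C@H](Cc2ccccc2)COC1=O
F14 | step 2 | (4R)-4-benzyl-3-[(2S,4S)-12-bromo-2,4-dimethyldodecanoyl]-1,3-oxazolidin-2-one | O=C([C@@H](C)C[C@@H](C)CCCCCCCCBr)N1[C@H](Cc2ccccc2)COC1=O
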